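Both benzene rings are cut at C1–C2 and C3–C4 (each ring: C1 acetyl, C2 OH, C3 prenyl, C4 OH, C5 bridge, C6 OH). Two features are exploited. Oxygen and carbon substituents alternate around each phloroglucinol ring, as a cyclobutenone–siloxyalkyne benzannulation requires. The chain C4–C5–CH(isobutyl)–C5'–C4' is the carbon backbone of 3-isobutylglutaric acid. The precursor is a bis-cyclobutenone in which each four-membered ring already carries the ketal-masked acetyl carbon, a silyloxy group and the shared isobutylmethine bridge. Heating it with a prenyl-substituted siloxyalkyne inserts two alkyne carbons into each ring and closes both hexasubstituted arenes, four C–C bonds, in one operation.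

Key step: step 6

Remark: the target is achiral; the only stereocentres on the route (C4 of each four-membered ring of the bis-cyclobutenone) form unselectively and disappear in the key step, so that compound is carried as a diastereomer mixture and all SMILES are written without stereodescriptors.

Step 1
Reactants: 1 ethyl pyruvate
Product: 2 ethyl 2-methyl-1,3-dioxolane-2-carboxylate
Conditions: HOCH2CH2OH, TsOH·H2O (cat.), toluene, reflux, Dean–Stark trap
Reagents that add atoms: ethylene glycol, OCCO
Why: Acid-catalysed ketalisation with azeotropic removal of water converts the electrophilic ketone carbonyl of the α-keto ester into the dioxolane and leaves the ester for step 2; no stereocentre is formed.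

Step 2
Reactants: 2 ethyl 2-methyl-1,3-dioxolane-2-carboxylate
Product: 4 triisopropyl{[(2-methyl-1,3-dioxolan-2-yl)ethynyl]oxy}silane, via lithium 2-(2-methyl-1,3-dioxolan-2-yl)ethynolate 3 (not isolated)
Conditions: CH2Br2, lithium 2,2,6,6-tetramethylpiperidide, THF, −78 °C; LiN(SiMe3)2; n-BuLi, −78 °C → rt; then i-Pr3SiOTf, −78 → 0 °C
Reagents that add atoms: dibromomethane, BrCBr; triisopropylsilyl trifluoromethanesulfonate, CC(C)[Si](OS(=O)(=O)C(F)(F)F)(C(C)C)C(C)C
Why: Kowalski ynolate synthesis, in which LiCHBr2 adds to the non-enolisable ester, Br/Li exchange on the derived dibromo enolate triggers the 1,2-shift of the dioxolanyl carbon to the ynolate, and the bulky silyl triflate should trap the ynolate on oxygen while the base-stable ketal is a spectator.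

Step 3
Reactants: 5 ethyl 4-methylpent-3-enoate
Product: 7 triisopropyl[(5-methylhex-4-en-1-yn-1-yl)oxy]silane, via lithium 5-methylhex-4-en-1-yn-1-olate 6 (not isolated)
Conditions: CH2Br2, lithium 2,2,6,6-tetramethylpiperidide, THF, −78 °C; LiN(SiMe3)2; n-BuLi, −78 °C → rt; then i-Pr3SiOTf, −78 → 0 °C
Reagents that add atoms: dibromomethane, BrCBr; triisopropylsilyl trifluoromethanesulfonate, CC(C)[Si](OS(=O)(=O)C(F)(F)F)(C(C)C)C(C)C
Why: The same Kowalski homologation and O-silylation should apply, because carbenoid addition to the ester at −78 °C is expected to outpace enolisation of the arylacetate-like α-CH2 and the trisubstituted alkene is inert to the bases.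

Step 4
Reactants: 8 3-isobutylglutaric acid [3-(2-methylpropyl)pentanedioic acid]
Product: 9 3-(2-methylpropyl)pentanedioyl dichloride
Conditions: SOCl2 (excess), DMF (cat.), 70 °C; distillation
Reagents that add atoms: thionyl chloride, ClS(Cl)=O
Why: Standard conversion of a dicarboxylic acid into its diacyl chloride with thionyl chloride under DMF catalysis, where excess reagent suppresses and distillation removes any cyclic anhydride.

Step 5
Reactants: 9 3-(2-methylpropyl)pentanedioyl dichloride; 4 triisopropyl{[(2-methyl-1,3-dioxolan-2-yl)ethynyl]oxy}silane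
Product: 11 4,4'-(3-methylbutane-1,1-diyl)bis[2-(2-methyl-1,3-dioxolan-2-yl)-3-(triisopropylsilyloxy)cyclobut-2-en-1-one] (diastereomer mixture), via bis-ketene 3-(2-methylpropyl)penta-1,4-diene-1,5-dione 10 (not isolated)
Conditions: 4 (2.2 equiv), Et3N, Et2O, rt, slow addition of 9; filtration; Et3N-deactivated SiO2 (removal of excess 4)
Reagents that add atoms: none
Why: Dehydrochlorination of each acyl chloride gives a ketene arm that the electron-rich ynol silyl ether should capture in situ by a polar ketene–alkyne [2+2] cycloaddition whose orientation (oxygen-free alkyne carbon to the ketene carbonyl carbon) places the dioxolanyl carbon at C2 and the silyloxy group at C3, while the C4 stereocentres form unselectively and are erased in step 6.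

Step 6
Reactants: 11 4,4'-(3-methylbutane-1,1-diyl)bis[2-(2-methyl-1,3-dioxolan-2-yl)-3-(triisopropylsilyloxy)cyclobut-2-en-1-one]; 7 triisopropyl[(5-methylhex-4-en-1-yn-1-yl)oxy]silane
Product: 12 2,2'-(3-methylbutane-1,1-diyl)bis[4-(2-methyl-1,3-dioxolan-2-yl)-6-(3-methylbut-2-en-1-yl)-3,5-bis(triisopropylsilyloxy)phenol]
Conditions: 7 (3 equiv), toluene, 80 → 110 °C, sealed tube, Ar
Reagents that add atoms: none
Why: Each cyclobutenone should open by thermal conrotatory 4π electrocyclic cleavage to a 3-silyloxy vinylketene with the bulky C4 substituent rotating outward; the ketene then adds siloxyalkyne 7 by [2+2] cycloaddition, and the resulting 4-vinylcyclobutenone opens again to a dienylketene. Each benzene ring is closed by thermal disrotatory 6π electrocyclisation of that dienylketene to a cyclohexa-2,4-dienone, which enolises to the phenol; in net terms the two alkyne carbons are inserted between C1 and C2 of each cyclobutenone, forming the C3–C4 and C1–C2 bonds of each arene. The closest known reaction is the Danheiser benzannulation of cyclobutenones with siloxyalkynes, here run twice in one molecule. No stereocentre is created, and those of 11 vanish on ring opening. The selectivity needed is the orientation of the alkyne, secured by attack of its oxygen-free, nucleophilic carbon on the electrophilic ketene carbonyl carbon, and capture by the alkyne in preference to the prenyl alkenes, secured by the far higher nucleophilicity of the ynol ether; excess 7 should also suppress ketene dimerisation and acylation of the new phenols. Any silyl migration between ring oxygens is irrelevant because step 7 removes all four silyl groups.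

Step 7
Reactants: 12 2,2'-(3-methylbutane-1,1-diyl)bis[4-(2-methyl-1,3-dioxolan-2-yl)-6-(3-methylbut-2-en-1-yl)-3,5-bis(triisopropylsilyloxy)phenol]
Product: 14 target 1,1'-[(3-methylbutane-1,1-diyl)bis[2,4,6-trihydroxy-5-(3-methylbut-2-en-1-yl)-3,1-phenylene]]di(ethan-1-one), via hexaphenol bis-ketal 13 (not isolated)
Conditions: Bu4NF, AcOH, THF, 0 °C; then 1 M aq. HCl, rt, short time, Ar
Reagents that add atoms: water, O
Why: Fluoride-mediated cleavage of the four aryl silyl ethers under acetic acid buffering, followed by brief acid-catalysed hydrolysis of the two dioxolanes through oxocarbenium ions stabilised by the electron-rich ring, should release the hydrogen-bonded aryl ketones, while cold dilute acid is too weak to cyclise the ortho-prenyl phenols to chromans or the bridge to a xanthene.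

Compound list
1 | ethyl pyruvate | CCOC(=O)C(C)=O | starting material
2 | ethyl 2-methyl-1,3-dioxolane-2-carboxylate | CCOC(=O)C1(C)OCCO1 | intermediate
3 | lithium 2-(2-methyl-1,3-dioxolan-2-yl)ethynolate (not isolated) | [Li+].[O-]C#CC1(C)OCCO1 | intermediate
4 | triisopropyl{[(2-methyl-1,3-dioxolan-2-yl)ethynyl]oxy}silane | CC1(C#CO[Si](C(C)C)(C(C)C)C(C)C)OCCO1 | intermediate
5 | ethyl 4-methylpent-3-enoate | CCOC(=O)CC=C(C)C | starting material
6 | lithium 5-methylhex-4-en-1-yn-1-olate (not isolated) | [Li+].[O-]C#CCC=C(C)C | intermediate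
7 | triisopropyl[(5-methylhex-4-en-1-yn-1-yl)oxy]silane | CC(C)=CCC#CO[Si](C(C)C)(C(C)C)C(C)C | intermediate
8 | 3-isobutylglutaric acid [3-(2-methylpropyl)pentanedioic acid] | CC(C)CC(CC(=O)O)CC(=O)O | starting material
9 | 3-(2-methylpropyl)pentanedioyl dichloride | CC(C)CC(CC(=O)Cl)CC(=O)Cl | intermediate
10 | 3-(2-methylpropyl)penta-1,4-diene-1,5-dione, bis-ketene (not isolated) | CC(C)CC(C=C=O)C=C=O | intermediate
11 | 4,4'-(3-methylbutane-1,1-diyl)bis[2-(2-methyl-1,3-dioxolan-2-yl)-3-(triisopropylsilyloxy)cyclobut-2-en-1-one], diastereomer mixture; ring numbering C1 carbonyl, C2 dioxolanyl, C3 silyloxy, C4 bridge | CC(C)CC(C1C(=O)C(C2(C)OCCO2)=C1O[Si](C(C)C)(C(C)C)C(C)C)C1C(=O)C(C2(C)OCCO2)=C1O[Si](C(C)C)(C(C)C)C(C)C | intermediate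
12 | 2,2'-(3-methylbutane-1,1-diyl)bis[4-(2-methyl-1,3-dioxolan-2-yl)-6-(3-methylbut-2-en-1-yl)-3,5-bis(triisopropylsilyloxy)phenol] | CC(C)CC(c1c(O)c(CC=C(C)C)c(O[Si](C(C)C)(C(C)C)C(C)C)c(C2(C)OCCO2)c1O[Si](C(C)C)(C(C)C)C(C)C)c1c(O)c(CC=C(C)C)c(O[Si](C(C)C)(C(C)C)C(C)C)c(C2(C)OCCO2)c1O[Si](C(C)C)(C(C)C)C(C)C | intermediate
13 | 2,2'-(3-methylbutane-1,1-diyl)bis[4-(2-methyl-1,3-dioxolan-2-yl)-6-(3-methylbut-2-en-1-yl)benzene-1,3,5-triol], hexaphenol bis-ketal (not isolated) | CC(C)CC(c1c(O)c(CC=C(C)C)c(O)c(C2(C)OCCO2)c1O)c1c(O)c(CC=C(C)C)c(O)c(C2(C)OCCO2)c1O | intermediate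
14 | 1,1'-[(3-methylbutane-1,1-diyl)bis[2,4,6-trihydroxy-5-(3-methylbut-2-en-1-yl)-3,1-phenylene]]di(ethan-1-one), achiral | CC(=O)c1c(O)c(CC=C(C)C)c(O)c(C(CC(C)C)c2c(O)c(CC=C(C)C)c(O)c(C(C)=O)c2O)c1O | target

Total step count: 7
Longest linear sequence: 5 steps (steps 1, 2, 5, 6, 7)

Steps most likely to fail

1. Step 6. The sequence may stall after the first annulation, ketene intermediates may acylate the newly formed phenols or dimerise, the siloxyalkyne may undergo thermal silyl shift to a silylketene, or the 6π closure to the crowded hexasubstituted ring may be too slow. Fallback: the bridge would be made last, so that each ring is built as a less crowded pentasubstituted arene; it sets out from 4 (and uses 7) and returns at 14. Ketene gas (from pyrolysis of diketene) passed into 4 should give 2-(2-methyl-1,3-dioxolan-2-yl)-3-(triisopropylsilyloxy)cyclobut-2-en-1-one F1. Heating F1 with 7 in toluene should give 4-(2-methyl-1,3-dioxolan-2-yl)-2-(3-methylbut-2-en-1-yl)-3,5-bis(triisopropylsilyloxy)phenol F2. Bu4NF/AcOH should give 2-(2-methyl-1,3-dioxolan-2-yl)-4-(3-methylbut-2-en-1-yl)benzene-1,3,5-triol F3, which dilute aqueous HCl should convert in the same flask into 1-[2,4,6-trihydroxy-3-(3-methylbut-2-en-1-yl)phenyl]ethan-1-one F4. Condensation of two equivalents of F4 with 3-methylbutanal (piperidine cat., EtOH; Knoevenagel condensation, then Michael addition of the second phloroglucinol to the ortho-quinone methide at the only free ring carbon) should give 14.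

2. Step 5. The first-formed enolate or ketene arm may be O-acylated intramolecularly by the second acyl chloride to a six-membered chloro-enol lactone, the ketene arms may dimerise, or the vinylogous silyl esters may hydrolyse during purification. Fallback: the two four-membered rings would be built one arm at a time, so that a ketene never faces an acyl chloride in the same molecule; it sets out from 8 and returns at 11. Ac2O at reflux should give 4-(2-methylpropyl)oxane-2,6-dione F5. Allyl alcohol with DMAP should open it to racemic 5-methyl-3-[2-oxo-2-(prop-2-en-1-yloxy)ethyl]hexanoic acid F6. (COCl)2 with catalytic DMF should give prop-2-en-1-yl 3-(2-chloro-2-oxoethyl)-5-methylhexanoate F7. Et3N should convert F7 into the ketene prop-2-en-1-yl 5-methyl-3-(2-oxoethenyl)hexanoate F8, which 4 should capture as prop-2-en-1-yl 5-methyl-3-[3-(2-methyl-1,3-dioxolan-2-yl)-4-oxo-2-(triisopropylsilyloxy)cyclobut-2-en-1-yl]hexanoate F9. Neutral allyl transfer with the zerovalent palladium complex Pd(PPh3)4 and sodium 2-ethylhexanoate should give sodium 5-methyl-3-[3-(2-methyl-1,3-dioxolan-2-yl)-4-oxo-2-(triisopropylsilyloxy)cyclobut-2-en-1-yl]hexanoate F10. (COCl)2 in CH2Cl2 at 0 °C should give 5-methyl-3-[3-(2-methyl-1,3-dioxolan-2-yl)-4-oxo-2-(triisopropylsilyloxy)cyclobut-2-en-1-yl]hexanoyl chloride F11. Et3N should then generate the ketene 4-(5-methyl-1-oxohex-1-en-3-yl)-2-(2-methyl-1,3-dioxolan-2-yl)-3-(triisopropylsilyloxy)cyclobut-2-en-1-one F12, which a second equivalent of 4 should capture to give 11.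

3. Step 2. The 1,2-shift of the dialkoxy-substituted carbon may be slow, the ynolate may lose alkoxide from its β-oxygenated carbon, or silylation may occur on carbon. Fallback: the ynolate would be reached by oxidation of an acetylide instead of carbenoid rearrangement; it sets out from 2 and returns at 4. i-Bu2AlH in CH2Cl2 at −78 °C should give 2-methyl-1,3-dioxolane-2-carbaldehyde F13. Ohira–Bestmann homologation (dimethyl (1-diazo-2-oxopropyl)phosphonate, K2CO3, MeOH) should give 2-ethynyl-2-methyl-1,3-dioxolane F14. n-BuLi should give lithium (2-methyl-1,3-dioxolan-2-yl)acetylide F15, which LiOOt-Bu should oxidise to ynolate 3, and i-Pr3SiOTf should then give 4.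

Further compounds
F1 | step 6 | 2-(2-methyl-1,3-dioxolan-2-yl)-3-(triisopropylsilyloxy)cyclobut-2-en-1-one | O=C1CC(O[Si](C(C)C)(C(C)C)C(C)C)=C1C1(C)OCCO1
F2 | step 6 | 4-(2-methyl-1,3-dioxolan-2-yl)-2-(3-methylbut-2-en-1-yl)-3,5-bis(triisopropylsilyloxy)phenol | Oc1cc(O[Si](C(C)C)(C(C)C)C(C)C)c(C2(C)OCCO2)c(O[Si](C(C)C)(C(C)C)C(C)C)c1CC=C(C)C
F3 | step 6 | 2-(2-methyl-1,3-dioxolan-2-yl)-4-(3-methylbut-2-en-1-yl)benzene-1,3,5-triol | CC1(c2c(O)cc(O)c(CC=C(C)C)c2O)OCCO1
F4 | step 6 | 1-[2,4,6-trihydroxy-3-(3-methylbut-2-en-1-yl)phenyl]ethan-1-one | CC(=O)c1c(O)cc(O)c(CC=C(C)C)c1O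
F5 | step 5 | 4-(2-methylpropyl)oxane-2,6-dione | CC(C)CC1CC(=O)OC(=O)C1
F6 | step 5 | 5-methyl-3-[2-oxo-2-(prop-2-en-1-yloxy)ethyl]hexanoic acid, racemic | C=CCOC(=O)CC(CC(C)C)CC(=O)O
F7 | step 5 | prop-2-en-1-yl 3-(2-chloro-2-oxoethyl)-5-methylhexanoate, racemic | C=CCOC(=O)CC(CC(C)C)CC(=O)Cl
F8 | step 5 | prop-2-en-1-yl 5-methyl-3-(2-oxoethenyl)hexanoate, racemic | C=CCOC(=O)CC(CC(C)C)C=C=O
F9 | step 5 | prop-2-en-1-yl 5-methyl-3-[3-(2-methyl-1,3-dioxolan-2-yl)-4-oxo-2-(triisopropylsilyloxy)cyclobut-2-en-1-yl]hexanoate, diastereomer mixture | C=CCOC(=O)CC(CC(C)C)C1C(=O)C(C2(C)OCCO2)=C1O[Si](C(C)C)(C(C)C)C(C)C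
F10 | step 5 | sodium 5-methyl-3-[3-(2-methyl-1,3-dioxolan-2-yl)-4-oxo-2-(triisopropylsilyloxy)cyclobut-2-en-1-yl]hexanoate, diastereomer mixture | [Na+].[O-]C(=O)CC(CC(C)C)C1C(=O)C(C2(C)OCCO2)=C1O[Si](C(C)C)(C(C)C)C(C)C
F11 | step 5 | 5-methyl-3-[3-(2-methyl-1,3-dioxolan-2-yl)-4-oxo-2-(triisopropylsilyloxy)cyclobut-2-en-1-yl]hexanoyl chloride, diastereomer mixture | O=C(Cl)CC(CC(C)C)C1C(=O)C(C2(C)OCCO2)=C1O[Si](C(C)C)(C(C)C)C(C)C
F12 | step 5 | 4-(5-methyl-1-oxohex-1-en-3-yl)-2-(2-methyl-1,3-dioxolan-2-yl)-3-(triisopropylsilyloxy)cyclobut-2-en-1-one, diastereomer mixture | CC(C)CC(C=C=O)C1C(=O)C(C2(C)OCCO2)=C1O[Si](C(C)C)(C(C)C)C(C)C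
F13 | step 2 | 2-methyl-1,3-dioxolane-2-carbaldehyde | O=CC1(C)OCCO1
F14 | step 2 | 2-ethynyl-2-methyl-1,3-dioxolane | C#CC1(C)OCCO1
F15 | step 2 | lithium (2-methyl-1,3-dioxolan-2-yl)acetylide | [Li]C#CC1(C)OCCO1
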